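Everything rests on cutting ring C of the flavonol at C4–C4a and O1–C2. Ring A is made as 2,4-diprenylphloroglucinol: its one remaining C–H carbon (future C4a) is flanked by two symmetry-related hydroxyls (one becomes O1, the other the 5-OH), so the C2–C3–C4 unit can be fused on with free phenols and only one possible outcome. The partner is a tert-butyl 2-benzoyloxy-3-oxopropanoate whose aryl group is the finished 2,2-dimethylchromene (ring B with its pyran ring). On heating it releases an aroyl(benzoyloxy)ketene, which C-acylates the phenol; cyclodehydration then closes the pyranone in the same operation. Benzoate methanolysis completes the target.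

Key step: step 6

Assumption: phenoxides present only in equilibrium under the basic conditions of steps 1 and 7 are treated as ionised forms of the numbered phenols, whereas the two enolates generated quantitatively with strong base (steps 4 and 5) are numbered as intermediates.

Step 1
Reactants: 1 phloroglucinol; 2 prenyl bromide (1-bromo-3-methylbut-2-ene)
Product: 3 2,4-diprenylphloroglucinol [2,4-bis(3-methylbut-2-en-1-yl)benzene-1,3,5-triol]
Conditions: 2 (2.0 equiv), KOH (2.1 equiv), H2O, 0 °C → rt; chromatography, monoprenyl fraction recycled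
Reagents that add atoms: none
Why: C-alkylation of the ambident phloroglucinolate, whose oxygens are hydrogen-bonded in water so that the soft allylic bromide is taken at carbon, is a standard phenolate C-prenylation, and because the three ring carbons of 1 and the two free carbons of the monoprenyl compound are each equivalent, ring dialkylation can give only one constitutional isomer.

Step 2
Reactants: 4 methyl 3-hydroxy-4-iodobenzoate; 5 2-methylbut-3-en-2-ol
Product: 6 methyl 3-hydroxy-4-[(E)-3-hydroxy-3-methylbut-1-en-1-yl]benzoate
Conditions: Pd(OAc)2 (5 mol%), P(o-tol)3 (10 mol%), Et3N (2 equiv), DMF, 90 °C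
Reagents that add atoms: none
Why: Mizoroki–Heck reaction, in which the aryl iodide adds oxidatively to zerovalent palladium (formed in situ from Pd(OAc)2), the aryl group is delivered to the terminal alkene carbon, and beta-hydride elimination can only give the E-styrenyl tertiary alcohol because the carbinol carbon bears no hydrogen.

Step 3
Reactants: 6 methyl 3-hydroxy-4-[(E)-3-hydroxy-3-methylbut-1-en-1-yl]benzoate
Product: 7 methyl 2,2-dimethyl-2H-chromene-7-carboxylate
Conditions: p-TsOH·H2O (5 mol%), toluene, 80 °C
Reagents that add atoms: none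
Why: Acid-catalysed cyclodehydration, in which ionisation of the tertiary allylic alcohol gives an allyl cation conjugated to the ortho-oxygenated arene where the former E double bond can rotate, after which the phenol oxygen captures the tertiary terminus and closes the 2,2-dimethylpyran ring, the position of the original iodide leaving no regiochemical alternative.

Step 4
Reactants: 7 methyl 2,2-dimethyl-2H-chromene-7-carboxylate; 8 tert-butyl acetate
Product: 10 tert-butyl 3-(2,2-dimethyl-2H-chromen-7-yl)-3-oxopropanoate, via lithium enolate of tert-butyl acetate 9 (not isolated)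
Conditions: 8 (3.0 equiv), LiN(i-Pr)2 (3.1 equiv), THF, −78 °C; then 7, −78 → −20 °C; aq. NH4Cl
Reagents that add atoms: none
Why: Crossed Claisen condensation, in which ester 7 has no alpha hydrogens and serves only as acceptor, the hindered enolate 9 self-condenses slowly at −78 °C, and the excess enolate turns the product into its unreactive enolate so that addition stops at the ketone stage.

Step 5
Reactants: 10 tert-butyl 3-(2,2-dimethyl-2H-chromen-7-yl)-3-oxopropanoate; 11 dibenzoyl peroxide
Product: 13 tert-butyl 2-(benzoyloxy)-3-(2,2-dimethyl-2H-chromen-7-yl)-3-oxopropanoate (racemic), via sodium enolate of the beta-ketoester 12 (not isolated)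
Conditions: NaH (1.05 equiv), THF, 0 °C; then 11 (1.0 equiv), 0 °C → rt; aq. NH4Cl
Reagents that add atoms: none
Why: Electrophilic alpha-oxygenation of a stabilised enolate, in which the carbon of 12 attacks the weak O–O bond of the peroxide in an ionic substitution with benzoate as leaving group (the classical benzoyloxylation of beta-dicarbonyl anions), the new stereocentre arising without control as the racemate, which is of no consequence because it later becomes the sp2 carbon C3, while the low temperature keeps the peroxide from homolysis that could involve the chromene alkene.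

Step 6
Reactants: 3 2,4-diprenylphloroglucinol; 13 tert-butyl 2-(benzoyloxy)-3-(2,2-dimethyl-2H-chromen-7-yl)-3-oxopropanoate
Product: 16 3-O-benzoate of the target, via aroyl(benzoyloxy)ketene 14 (not isolated), via 2-benzoyloxy-1,3-diketone 15 (not isolated)
Conditions: 3 (1.0 equiv), 13 (1.3 equiv, slow addition), Ph2O, 150 °C then 210 °C, Ar stream (−t-BuOH, −H2O)
Reagents that add atoms: none
Why: Proposed new method: heating the enolisable tert-butyl beta-ketoester 13 should expel tert-butanol and give acylketene 14, as tert-butyl acetoacetates are known to do; ester formation at a phenol oxygen of 3 can revert to the ketene at this temperature, whereas attack of the single, strongly nucleophilic ring C–H carbon of 3 on the ketene carbon is not reversible and delivers diketone 15 with the new C4–C4a bond. One of the two equivalent flanking hydroxyls then adds to the aryl ketone carbonyl (6-exo-trig, hemiketal) and loss of water forms O1–C2 and aromatises the gamma-pyranone, the only ring closed here. The closest known reaction type is the acid-free thermal condensation of phloroglucinol with aroylacetates to 5,7-dihydroxyflavones (Mentzer chromone synthesis), which has not been run with an alpha-acyloxy aroylacetate or with a free prenylated phloroglucinol. No stereocentre is created, because the racemic alpha carbon of 13 ends as the sp2 carbon C3. The step needs chromone and not coumarin closure, reaction at carbon and not only at oxygen, one annulation site, and survival of the ortho-prenylphenol and chromene units: the neutral ketene route makes the ester carbon the carbon electrophile (coumarin formation would need acid activation of the ketone), the absence of acid spares the prenyl groups from chroman formation, and the symmetry of 3 offers a single site.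

Step 7
Reactants: 16 3-O-benzoate of the target
Product: 17 target
Conditions: K2CO3 (0.5 equiv), degassed MeOH, Ar, 0 °C → rt; dilute aq. citric acid
Reagents that add atoms: none
Why: Base-catalysed transesterification (Zemplén-type methanolysis), in which the benzoate of the acidic 3-enol is an activated ester that methoxide in equilibrium with K2CO3 should cleave at room temperature, together with any benzoyl group that migrated to a phenol in step 6, while prenyl, chromene and pyranone units are inert and exclusion of air protects the flavonolate from oxidative ring cleavage.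

Compound list
1 | phloroglucinol | Oc1cc(O)cc(O)c1 | starting material
2 | prenyl bromide | CC(C)=CCBr | starting material
3 | 2,4-diprenylphloroglucinol | CC(C)=CCc1c(O)cc(O)c(CC=C(C)C)c1O | intermediate
4 | methyl 3-hydroxy-4-iodobenzoate | COC(=O)c1ccc(I)c(O)c1 | starting material
5 | 2-methylbut-3-en-2-ol | C=CC(C)(C)O | starting material
6 | methyl 3-hydroxy-4-[(E)-3-hydroxy-3-methylbut-1-en-1-yl]benzoate | COC(=O)c1ccc(/C=C/C(C)(C)O)c(O)c1 | intermediate
7 | methyl 2,2-dimethyl-2H-chromene-7-carboxylate | COC(=O)c1ccc2c(c1)OC(C)(C)C=C2 | intermediate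
8 | tert-butyl acetate | CC(=O)OC(C)(C)C | starting material
9 | lithium enolate of tert-butyl acetate (not isolated) | C=C(O[Li])OC(C)(C)C | intermediate
10 | tert-butyl 3-(2,2-dimethyl-2H-chromen-7-yl)-3-oxopropanoate | CC(C)(C)OC(=O)CC(=O)c1ccc2c(c1)OC(C)(C)C=C2 | intermediate
11 | dibenzoyl peroxide | O=C(OOC(=O)c1ccccc1)c1ccccc1 | starting material
12 | sodium (Z)-enolate of beta-ketoester 10 (not isolated) | [Na]O/C(=C\C(=O)OC(C)(C)C)c1ccc2c(c1)OC(C)(C)C=C2 | intermediate
13 | tert-butyl 2-(benzoyloxy)-3-(2,2-dimethyl-2H-chromen-7-yl)-3-oxopropanoate (racemic) | CC(C)(C)OC(=O)C(OC(=O)c1ccccc1)C(=O)c1ccc2c(c1)OC(C)(C)C=C2 | intermediate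
14 | aroyl(benzoyloxy)ketene, 1-(2,2-dimethyl-2H-chromen-7-yl)-1,3-dioxoprop-2-en-2-yl benzoate (not isolated) | O=C=C(OC(=O)c1ccccc1)C(=O)c1ccc2c(c1)OC(C)(C)C=C2 | intermediate
15 | 2-(benzoyloxy)-1-(2,2-dimethyl-2H-chromen-7-yl)-3-[2,4,6-trihydroxy-3,5-bis(3-methylbut-2-en-1-yl)phenyl]propane-1,3-dione (racemic, not isolated) | CC(C)=CCc1c(O)c(CC=C(C)C)c(O)c(C(=O)C(OC(=O)c2ccccc2)C(=O)c2ccc3c(c2)OC(C)(C)C=C3)c1O | intermediate
16 | 5,7-dihydroxy-2-(2,2-dimethyl-2H-chromen-7-yl)-6,8-bis(3-methylbut-2-en-1-yl)-4-oxo-4H-chromen-3-yl benzoate | CC(C)=CCc1c(O)c(CC=C(C)C)c2oc(-c3ccc4c(c3)OC(C)(C)C=C4)c(OC(=O)c3ccccc3)c(=O)c2c1O | intermediate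
17 | 3,5,7-trihydroxy-2-(2,2-dimethyl-2H-chromen-7-yl)-6,8-bis(3-methylbut-2-en-1-yl)-4H-chromen-4-one (achiral) | CC(C)=CCc1c(O)c(CC=C(C)C)c2oc(-c3ccc4c(c3)OC(C)(C)C=C4)c(O)c(=O)c2c1O | target

Total step count: 7. Longest linear sequence: 6 steps (4 → 6 → 7 → 10 → 13 → 16 → 17); the ring A fragment 3 joins after one step.

Steps most likely to fail

Step 6 (proposed new method). What may go wrong: loss of isobutene and carbon dioxide from 13 in place of ketene formation, dimerisation of the ketene, benzoyl transfer onto the phenols outrunning C-acylation, or heat-induced cyclisation of a prenyl group onto a neighbouring hydroxyl. The fallback builds ring C by the Algar–Flynn–Oyamada sequence (known chemistry), sets out from 2 and 7 and returns at 17. Commercial 2,4,6-trihydroxyacetophenone is C-prenylated twice with 2 (aq. KOH, 0 °C) to give 2,4,6-trihydroxy-3,5-diprenylacetophenone F1. MOMCl (2.2 equiv) and i-Pr2NEt in CH2Cl2 cap the 4-OH and one chelated OH to give 2-hydroxy-4,6-bis(methoxymethoxy)-3,5-diprenylacetophenone F2. Separately, 7 is reduced with i-Bu2AlH (CH2Cl2, −78 °C) to (2,2-dimethyl-2H-chromen-7-yl)methanol F3 and oxidised with MnO2 (CH2Cl2, rt) to 2,2-dimethyl-2H-chromene-7-carbaldehyde F4. Claisen–Schmidt condensation of F2 with F4 (KOH, EtOH, rt) should give the (E)-2'-hydroxychalcone F5. NaOH and 30% H2O2 in MeOH (0 °C → rt) should then close and oxidise it to the target's 5,7-bis(methoxymethyl) ether F6, and brief treatment with HCl in MeOH (rt to 40 °C) removes both MOM groups to give 17.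

Step 1. What may go wrong: statistical under- and over-alkylation, O-alkylation and dearomatising geminal dialkylation leave little of the wanted ring-dialkylated material. The fallback uses directed ortho-metalation, sets out from 1 and returns at 3. Compound 1 is converted into 1,3,5-tris(methoxymethoxy)benzene F7 (NaH, MOMCl, DMF, 0 °C). Lithiation between two MOM ethers (n-BuLi, THF, 0 °C) and quenching with 2 gives 2-prenyl-1,3,5-tris(methoxymethoxy)benzene F8. A second lithiation and prenylation at one of the two remaining equivalent positions gives 2,4-diprenyl-1,3,5-tris(methoxymethoxy)benzene F9, and HCl in MeOH (rt) then frees 3.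

Step 3. What may go wrong: the E alkene cannot close directly, so ring formation depends on ionisation and bond rotation in the allyl cation, which the para ester slows; elimination to the diene and cationic oligomerisation may then take over. The fallback is an alkyne route that delivers the Z alkene, sets out from 4 and returns at 7. Sonogashira coupling of 4 with 2-methylbut-3-yn-2-ol (PdCl2(PPh3)2, CuI, Et3N, rt, to avoid benzofuran formation) gives methyl 3-hydroxy-4-(3-hydroxy-3-methylbut-1-yn-1-yl)benzoate F10. Semihydrogenation (H2, Pd/CaCO3 poisoned with Pb(OAc)2, quinoline, EtOAc) gives methyl 3-hydroxy-4-[(Z)-3-hydroxy-3-methylbut-1-en-1-yl]benzoate F11, in which phenol and carbinol sit on the same side, so that a trace of acid (PPTS, CH2Cl2, rt) should close the pyran ring to 7.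

Further compounds
F1 | step 6 | 2,4,6-trihydroxy-3,5-diprenylacetophenone | CC(=O)c1c(O)c(CC=C(C)C)c(O)c(CC=C(C)C)c1O
F2 | step 6 | 2-hydroxy-4,6-bis(methoxymethoxy)-3,5-diprenylacetophenone | CC(=O)c1c(O)c(CC=C(C)C)c(OCOC)c(CC=C(C)C)c1OCOC
F3 | step 6 | (2,2-dimethyl-2H-chromen-7-yl)methanol | OCc1ccc2c(c1)OC(C)(C)C=C2
F4 | step 6 | 2,2-dimethyl-2H-chromene-7-carbaldehyde | O=Cc1ccc2c(c1)OC(C)(C)C=C2
F5 | step 6 | (E)-3-(2,2-dimethyl-2H-chromen-7-yl)-1-[2-hydroxy-4,6-bis(methoxymethoxy)-3,5-bis(3-methylbut-2-en-1-yl)phenyl]prop-2-en-1-one | COCOc1c(CC=C(C)C)c(O)c(C(=O)/C=C/c2ccc3c(c2)OC(C)(C)C=C3)c(OCOC)c1CC=C(C)C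
F6 | step 6 | 5,7-bis(methoxymethyl) ether of the target | COCOc1c(CC=C(C)C)c(OCOC)c2c(=O)c(O)c(-c3ccc4c(c3)OC(C)(C)C=C4)oc2c1CC=C(C)C
F7 | step 1 | 1,3,5-tris(methoxymethoxy)benzene | COCOc1cc(OCOC)cc(OCOC)c1
F8 | step 1 | 2-prenyl-1,3,5-tris(methoxymethoxy)benzene | COCOc1cc(OCOC)c(CC=C(C)C)c(OCOC)c1
F9 | step 1 | 2,4-diprenyl-1,3,5-tris(methoxymethoxy)benzene | COCOc1cc(OCOC)c(CC=C(C)C)c(OCOC)c1CC=C(C)C
F10 | step 3 | methyl 3-hydroxy-4-(3-hydroxy-3-methylbut-1-yn-1-yl)benzoate | COC(=O)c1ccc(C#CC(C)(C)O)c(O)c1
F11 | step 3 | methyl 3-hydroxy-4-[(Z)-3-hydroxy-3-methylbut-1-en-1-yl]benzoate | COC(=O)c1ccc(/C=C\C(C)(C)O)c(O)c1
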